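**Numbering used throughout** (full names and SMILES are in the compound list)

1 1,3,5-tris(benzyloxy)benzene · 2 2,4,6-tris(benzyloxy)benzaldehyde · 3 methyl 4,5-dibromofuran-2-carboxylate · 4 4-(benzyloxy)phenylboronic acid · 5 4-bromo-5-aryl-2-furoate · 6 furylmagnesium intermediate · 7 furyl aryl carbinol · 8 4-aroyl-5-aryl-2-furoate · 9 furoic acid · 10 furoyl chloride · 11 furyl diazo ketone · 12 1-(benzyloxy)-4-bromobenzene · 13 ethyl 4-chloro-4-oxobutanoate · 14 arylmagnesium bromide · 15 γ-keto ester · 16 (S)-γ-hydroxy ester · 17 its triethylsilyl ether · 18 lithium ynolate · 19 siloxyalkyne · 20 furylketene · 21 siloxycyclobutenone · 22 dienylketene · 23 benzannulation product · 24 phenol carbinol · 25 (R)-flavan silyl ether · 26 C5' phenol · 27 hexaphenol (open aroylbenzofuran) · 28 target.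

Locants: O1, C2, C3, C4, C4a–C8a for the chromanone part; primed locants for the flavan part (O1', C2', C3', C4', C4a'–C8a'); O7' is the furan oxygen on C7'.

## Analysis of the target

Compound 28 has a fused pentacyclic core. A 5,7-dihydroxychroman-4-one (ring A and pyranone ring C) shares its C2–C3 bond with a dihydrofuran ring (O7', C2, C3, C8', C7'), which is fused to the arene of a 4'-hydroxyflavan; C2 carries a second 4-hydroxyphenyl group. There are three stereocentres. The diaryl ketal carbon C2 (S) and the neighbouring methine C3 (S) are locked cis by the 6/5 ring fusion and behave as one stereochemical element. The benzylic ether carbon C2' (R) lies on the far side of the flavan arene and cannot steer that pair. The ketal is the oxa-Michael adduct of a phenol onto a 3-aroylbenzofuran, so it can reopen under base and ionise under acid; C3 is α to the ketone, C2'–O1' is a benzylic ether, and five free phenols make the compound sensitive to air and base. The first difficulty is the flavan arene (C4a', C5', C6', C7', C8', C8a'). It is a pentasubstituted phloroglucinol whose three oxygens have three different roles: pyran O1' on C8a', free hydroxyl on C5', furan O7' on C7'. Substitution chemistry on a 5,7-dioxygenated flavan distinguishes neither these oxygens nor C6' from C8'. The second difficulty is the configuration of the C2/C3 pair relative to the remote C2'. The strategy rests on the flavan arene: its six carbons are built de novo so that the three oxygens emerge already differentiated.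

## Retrosynthetic reasoning

**28 ⇒ 27 (cut O1–C2).** The ketal is opened in the retro-oxa-Michael sense to the 3-aroyl-2-arylbenzofuran 27. The cut is made here because the ketal is the most labile function, so forming it last means no other step has to tolerate it. C2 and C3 then arise together, and the cis fusion is enforced by the ring. The forward step has to choose one face of a flat benzofuran; C2' is too far away to do so, which leaves the choice to a chiral base.

**27 ⇒ 26 ⇒ 25 (protecting groups).** All phenols that must pass through organometallic steps are carried as benzyl ethers and released together by hydrogenolysis. The C5' oxygen is carried as the silyl ether that the alkyne partner brings in, so it needs no protection step of its own.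

**25 ⇒ 24 ⇒ 23 (cut O1'–C2').** The pyran ring is opened to a phenol and a benzylic carbinol. In 24 the C8a' hydroxyl is the only free phenol, so the closure cannot go to the C5' oxygen. C2' is taken from an (S)-carbinol that closes with inversion, so the stereocentre comes from a ketone reduction.

**23 ⇒ 11 + 19 (cut C4a'–C8a', C5'–C6' and C8'–C8a').** The benzene ring is taken apart into the furyl diazo ketone 11 and the siloxyalkyne 19. The Wolff shift that links C6' to C7' is the fourth bond made in the forward step. This is the only place where the three oxygens can be told apart by origin: ketene oxygen, alkyne oxygen, furan oxygen. The forward reaction has to deliver the alkyl chain between the two new oxygens and close onto the single free furan β-carbon.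

**19 ⇒ 17 ⇒ 16 ⇒ 15 ⇒ 12 + 13.** The ynol ether is traced to an ester by an ester-to-ynolate homologation. The ester is traced to the γ-keto ester 15, whose reduction sets the only stereocentre of the fragment. 15 is assembled from the aryl bromide 12 and the half-ester chloride 13. An acylation of an arylmagnesium reagent is chosen over a Lewis-acid Friedel–Crafts reaction, which would endanger the benzyl ether.

**11 ⇒ 9 ⇒ 8 ⇒ 7 ⇒ 5 + 2; 5 ⇒ 3 + 4; 2 ⇒ 1.** The diazo ketone comes from the furoic acid 9. The aroyl group is not introduced by electrophilic aroylation of the furan, because a Lewis acid would threaten the ortho benzyloxy groups and the electron-rich aryl ring would compete. Instead the two bromine atoms of 3 fix the positions: the α-bromide is replaced by the aryl group of 4, and the β-bromide is converted into a carbon nucleophile that adds to aldehyde 2. Aldehyde 2 comes from the symmetric triether 1 by formylation.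

## Alternatives that were turned down

**Alternative 1: carbonylative three-component assembly of the furan ring.**
- Disconnection: C2–O7', C3–C4 and C4–C4a. The benzofuran and its aroyl group are made at once from the alkynylphenol A2, CO and the aryl iodide A3, giving the hexabenzyl compound A1.
- Forward key step: under Pd(PPh3)4 an aroylpalladium species activates the alkyne, the phenol attacks, and reductive elimination closes the furan.
- For it: it is highly convergent, uses no diazo compound and no light, and belongs to a known class (carbonylative annulation of ortho-alkynylphenols). On convergence at the coupling stage it is stronger than the chosen route.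
- Against it: A2 must carry the alkyne on C8' and not on C6', with a free 7'-OH beside a protected 5'-oxygen. That is the same phloroglucinol differentiation problem, moved to a flavan where electronic bias between C6' and C8' is small. A3 is doubly ortho-substituted and electron-rich, so oxidative addition and CO insertion are slow, and cyclisation without CO uptake is a likely competitor.
- Comparison: the chosen route has a longer build-up but makes the oxygen pattern unambiguous by construction.

**Alternative 2: ortho-quinone methide cycloaddition closing the flavan ring last.**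
- Disconnection: C3'–C4' and O1'–C2'. The hydroxybenzyl alcohol A5 (the preformed ketal core) and 4-vinylphenol A6 give A4, the tetrabenzyl ether of 28.
- Forward key step: a chiral BINOL-derived phosphoric acid dehydrates A5 to the quinone methide, which adds A6 in a hetero-Diels–Alder reaction.
- For it: C2' is introduced catalytically at the very end, and the step count after the core is low. On late-stage economy it is stronger.
- Against it: the acid that must ionise a benzylic alcohol meets a diaryl ketal that ionises or reopens under the same conditions. A primary hydroxymethyl group gives an unstabilised quinone methide. A6 polymerises under acid. The core A5 still needs the differentiated arene plus a regioselective hydroxymethylation. The ketal of A5 must be made enantioselectively with no resident stereocentre, whereas in the chosen route the same closure gives diastereomers that can be separated.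
- Comparison: the chosen route sets C2' early by a reliable ketone reduction and keeps the ketal out of every acidic step.

**Alternative 3: oxidative 1,2-aryl shift (chalcone to isoflavone type).**
- Disconnection: C3–C8' and C2–O1. The chalcone A8 rearranges to the 3-(flavan-8'-yl)chromone A7.
- Forward key step: PhI(OAc)2 in acidic methanol, or Tl(NO3)3, adds to the double bond, the flavan aryl group migrates from the β- to the α-carbon, and the acetal cyclises onto the ring A phenol.
- For it: the rearrangement is well understood, electron-rich aryl groups migrate well, and A8 comes from a simple aldol condensation. On robustness of the individual key reaction it is at least equal.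
- Against it: A7 has hydrogen at C2, so the 4-hydroxyphenyl group still has to be attached there, and the ketal closure, with the same facial problem, comes after that. The aldehyde precursor of A8 needs C8' versus C6' formylation of a flavan. The oxidants meet an electron-rich flavan with a benzylic ether.
- Comparison: more steps remain after its key step than after the benzannulation, and it does not address the oxygen differentiation.

Key step: step 11

Assumption: the descriptors used (C2 S, C3 S, C2' R) are those encoded by the target SMILES, with C2/C3 cis-fused; compounds 1, 3, 4, 12 and 13 are taken as catalogue materials.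

## Route

**Step 1**
Reactants: 1 1,3,5-tris(benzyloxy)benzene
Product: 2 2,4,6-tris(benzyloxy)benzaldehyde
Conditions: POCl3, DMF, 0 °C → rt; aq. NaOAc
Reagents that add atoms: N,N-dimethylformamide, CN(C)C=O (formyl carbon); water, O (formyl oxygen, on hydrolysis of the iminium salt)
Why: Vilsmeier–Haack formylation; the chloroiminium ion attacks the single type of ring position of the symmetric, strongly activated triether, and the iminium product is deactivated towards a second attack.

**Step 2**
Reactants: 3 methyl 4,5-dibromofuran-2-carboxylate; 4 4-(benzyloxy)phenylboronic acid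
Product: 5 methyl 5-[4-(benzyloxy)phenyl]-4-bromofuran-2-carboxylate
Conditions: Pd(PPh3)4 (3 mol%), Na2CO3, DME–H2O, 70 °C, one equivalent of 4
Reagents that add atoms: none
Why: Suzuki–Miyaura coupling; oxidative addition of zerovalent palladium is faster at the C5–Br bond (α to the ring oxygen and conjugated with the ester) than at the β C4–Br bond, so monoarylation at C5 is expected.

**Step 3**
Reactants: 5 methyl 5-[4-(benzyloxy)phenyl]-4-bromofuran-2-carboxylate; 2 2,4,6-tris(benzyloxy)benzaldehyde
Product: 7 methyl 5-[4-(benzyloxy)phenyl]-4-{hydroxy[2,4,6-tris(benzyloxy)phenyl]methyl}furan-2-carboxylate (racemic at the carbinol carbon), via furylmagnesium chloride 6 (not isolated)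
Conditions: i-PrMgCl·LiCl, THF, −40 °C; then 2, −40 → 0 °C; aq. NH4Cl
Reagents that add atoms: isopropylmagnesium chloride–lithium chloride, CC(C)[Mg]Cl.[Li+].[Cl-] (Mg and Cl of 6 only)
Why: Bromine–magnesium exchange with the LiCl-activated (turbo) Grignard reagent at a temperature at which the methyl ester is inert, then 1,2-addition to the aldehyde. The carbinol stereocentre forms as a racemate and is erased in step 4.

**Step 4**
Reactants: 7 the furyl aryl carbinol
Product: 8 methyl 5-[4-(benzyloxy)phenyl]-4-[2,4,6-tris(benzyloxy)benzoyl]furan-2-carboxylate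
Conditions: Dess–Martin periodinane, NaHCO3, CH2Cl2, rt
Reagents that add atoms: none
Why: Dess–Martin oxidation of a doubly benzylic secondary alcohol; the buffered, non-acidic medium avoids ionisation of this electron-rich diarylcarbinol.

**Step 5**
Reactants: 8 the aroylfuran methyl ester
Product: 9 5-[4-(benzyloxy)phenyl]-4-[2,4,6-tris(benzyloxy)benzoyl]furan-2-carboxylic acid
Conditions: LiOH, THF–MeOH–H2O, rt; then 1 M HCl to pH 3
Reagents that add atoms: lithium hydroxide, [Li+].[OH-] (hydroxyl oxygen of the acid)
Why: Saponification of an unhindered 2-furoate; the diaryl ketone has no α-hydrogen and is shielded by two ortho benzyloxy groups.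

**Step 6**
Reactants: 9 the furoic acid
Product: 11 2-diazo-1-{5-[4-(benzyloxy)phenyl]-4-[2,4,6-tris(benzyloxy)benzoyl]furan-2-yl}ethanone, via furoyl chloride 10 (not isolated)
Conditions: (COCl)2, DMF (cat.), CH2Cl2, 0 °C → rt; evaporate; CH2N2 (3 equiv), Et2O–THF, 0 °C
Reagents that add atoms: oxalyl chloride, ClC(=O)C(=O)Cl (chlorine of 10 only); diazomethane, C=[N+]=[N-]
Why: Acid chloride formation followed by acylation of diazomethane (first stage of the Arndt–Eistert sequence). Excess diazomethane takes up HCl, so no chloromethyl ketone forms, and the hindered diaryl ketone does not react.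

**Step 7**
Reactants: 12 1-(benzyloxy)-4-bromobenzene; 13 ethyl 4-chloro-4-oxobutanoate
Product: 15 ethyl 4-[4-(benzyloxy)phenyl]-4-oxobutanoate, via arylmagnesium bromide 14 (not isolated)
Conditions: Mg, THF, rt; then added to 13, Fe(acac)3 (3 mol%), THF, −78 °C
Reagents that add atoms: magnesium, [Mg] (in 14 only)
Why: Grignard formation and Fe(acac)3-catalysed acylation by the acid chloride, which at −78 °C is far faster than addition to the ester or to the product ketone. No Lewis acid touches the benzyl ether.

**Step 8**
Reactants: 15 the γ-keto ester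
Product: 16 ethyl (4S)-4-[4-(benzyloxy)phenyl]-4-hydroxybutanoate
Conditions: (R)-2-methyl-CBS-oxazaborolidine (10 mol%), BH3·SMe2, THF, −20 °C; MeOH quench, cold neutral work-up
Reagents that add atoms: none
Why: Corey–Bakshi–Shibata reduction; with the aryl group as the large and the CH2 chain as the small substituent, the (R)-catalyst should give the (S)-carbinol, as it does with acetophenone. Borane does not reduce the ester at this temperature.

**Step 9**
Reactants: 16 the (S)-hydroxy ester (used crude)
Product: 17 ethyl (4S)-4-[4-(benzyloxy)phenyl]-4-(triethylsilyloxy)butanoate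
Conditions: TESCl, imidazole, DMF, 0 °C
Reagents that add atoms: chlorotriethylsilane, CC[Si](Cl)(CC)CC
Why: Silylation of the secondary alcohol, done at once so that γ-lactone formation cannot compete. Triethylsilyl is chosen because it can later be removed in the presence of an aryl triisopropylsilyl ether.

**Step 10**
Reactants: 17 the silyloxy ester
Product: 19 (S)-1-[4-(benzyloxy)phenyl]-1-(triethylsilyloxy)-5-(triisopropylsilyloxy)pent-4-yne, via lithium ynolate 18 (not isolated)
Conditions: CH2Br2, LiTMP, THF, −78 °C; 17; LiHMDS; n-BuLi, −78 → 0 °C; TIPSCl, −78 °C → rt; rapid filtration through Et3N-deactivated silica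
Reagents that add atoms: dibromomethane, BrCBr (new alkyne carbon); n-butyllithium, [Li]CCCC (lithium of 18 only); chlorotriisopropylsilane, CC(C)[Si](Cl)(C(C)C)C(C)C
Why: Kowalski ester homologation stopped at the ynolate: LiCHBr2 adds to the ester, and the dibromo ketone enolate undergoes Br/Li exchange and 1,2-shift of the alkyl group to give 18. The bulky silyl chloride silylates 18 on oxygen. The stereocentre is not adjacent to any reacting atom.

**Step 11 (key step)**
Reactants: 11 the furyl diazo ketone; 19 the siloxyalkyne (1.3 equiv)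
Product: 23 {2-[4-(benzyloxy)phenyl]-5-{(3S)-3-[4-(benzyloxy)phenyl]-3-(triethylsilyloxy)propyl}-4-hydroxy-6-(triisopropylsilyloxy)-1-benzofuran-3-yl}[2,4,6-tris(benzyloxy)phenyl]methanone, via furylketene 20 (not isolated), via siloxycyclobutenone 21 (not isolated), via dienylketene 22 (not isolated)
Conditions: ClCH2CH2Cl (degassed), hν (blue LEDs, 450 nm), rt; then 80 °C in the dark
Reagents that add atoms: none
Why: This is the Danheiser benzannulation in its diazo ketone form, known for heteroaryl α-diazo ketones with siloxyalkynes. Visible-light Wolff rearrangement of 11 (loss of N2 and 1,2-shift of the furyl group, which makes the C6'–C7' link) gives furylketene 20. The nucleophilic, alkyl-bearing carbon of the polarised siloxyalkyne attacks the ketene carbonyl carbon and the [2+2] cycloaddition finishes at the siloxy carbon, giving 21 with the new bonds C4a'–C8a' and C5'–C6'. At 80 °C 21 opens by four-electron electrocyclic cleavage of its C8a'–C6' bond to dienylketene 22. The benzene ring is then closed by six-electron disrotatory electrocyclisation of C8a' onto the free furan β-carbon C8', the only available ortho position, followed by tautomerisation to the phenol. No stereocentre is created, since the sp3 carbon of 21 is lost again, and the remote (S)-carbinol is untouched. The selectivity needed is regiochemical and is secured by the donor oxygen of the ynol ether, which fixes the orientation of the [2+2] step: the chain lies between the two new oxygens, the ketene oxygen becomes the free C8a' phenol, the alkyne oxygen the silylated C5' oxygen, and the furan oxygen becomes O7'. Light of 450 nm should be absorbed by the diazo ketone but not by the aroylfuran ketone, which avoids δ-hydrogen abstraction from the ortho benzyloxy groups, and the hindered, hydrogen-bonded product phenol is a poor trap for the ketene.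

**Step 12**
Reactants: 23 the benzannulation product
Product: 24 {2-[4-(benzyloxy)phenyl]-5-{(3S)-3-[4-(benzyloxy)phenyl]-3-hydroxypropyl}-4-hydroxy-6-(triisopropylsilyloxy)-1-benzofuran-3-yl}[2,4,6-tris(benzyloxy)phenyl]methanone
Conditions: HF·pyridine, pyridine, THF, 0 °C
Reagents that add atoms: none
Why: Buffered HF·pyridine cleaves the alkyl triethylsilyl ether much faster than the hindered aryl triisopropylsilyl ether, and the near-neutral medium does not ionise the benzylic carbinol.

**Step 13**
Reactants: 24 the phenol carbinol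
Product: 25 [(2R)-2,8-bis[4-(benzyloxy)phenyl]-5-(triisopropylsilyloxy)-3,4-dihydro-2H-furo[2,3-h]chromen-9-yl][2,4,6-tris(benzyloxy)phenyl]methanone
Conditions: PPh3, DIAD, toluene, −20 °C → rt
Reagents that add atoms: none
Why: Intramolecular Mitsunobu etherification: the only free phenol (C8a'–OH) displaces the activated benzylic oxygen in a 6-exo-tet SN2 closure with inversion, turning the (S)-carbinol into (R)-C2'. The C5' oxygen is blocked as its silyl ether, so the isomeric closure is excluded, and the non-polar solvent disfavours ionisation.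

**Step 14**
Reactants: 25 the flavan silyl ether
Product: 26 [(2R)-2,8-bis[4-(benzyloxy)phenyl]-5-hydroxy-3,4-dihydro-2H-furo[2,3-h]chromen-9-yl][2,4,6-tris(benzyloxy)phenyl]methanone
Conditions: TBAF, AcOH, THF, 0 °C
Reagents that add atoms: none
Why: Fluoride cleavage of the aryl silyl ether, buffered with acetic acid so that no free phenoxide is exposed.

**Step 15**
Reactants: 26 the pentabenzyl ether
Product: 27 [(2R)-5-hydroxy-2,8-bis(4-hydroxyphenyl)-3,4-dihydro-2H-furo[2,3-h]chromen-9-yl](2,4,6-trihydroxyphenyl)methanone
Conditions: H2 (1 atm), Pd/C (10%), EtOAc–THF, rt; filtered under argon and used at once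
Reagents that add atoms: none
Why: Hydrogenolysis of five aryl benzyl ethers. These should cleave faster than the cyclic benzylic C2'–O1' ether, and the tetrasubstituted furan double bond and the hindered diaryl ketone should not be reduced at 1 atm in a neutral solvent.

**Step 16**
Reactants: 27 the open aroylbenzofuran hexaphenol
Product: 28 the target, (2S,3S,2'R)-ketal
Conditions: quinidine or quinine (1.0 equiv, the alkaloid of the sense that gives (2S,3S,2'R)-28), THF–toluene, −20 °C; quench with cold aq. citric acid
Reagents that add atoms: none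
Why: Proposed new method: an ortho hydroxyl of the 2,4,6-trihydroxybenzoyl group adds to C2 of the 3-aroylbenzofuran (a vinylogous ester) and C3 is protonated on the opposite face, as the cis fusion demands; the alkaloid is expected to act as a bifunctional base (quinuclidine nitrogen on the phenol, C9 hydroxyl on the carbonyl) and so to distinguish the two faces of the flat benzofuran, which the remote C2' cannot; the closest known reaction type is the cinchona-alkaloid-mediated cyclisation of 2'-hydroxychalcones to flavanones, and what is new is its use on a furan C2=C3 bond with loss of furan aromaticity and with a ketal carbon as the new stereocentre.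

## Compound list

1 | 1,3,5-tris(benzyloxy)benzene | c1ccc(COc2cc(OCc3ccccc3)cc(OCc3ccccc3)c2)cc1 | starting material
2 | 2,4,6-tris(benzyloxy)benzaldehyde | O=Cc1c(OCc2ccccc2)cc(OCc2ccccc2)cc1OCc1ccccc1 | intermediate
3 | methyl 4,5-dibromofuran-2-carboxylate | COC(=O)c1cc(Br)c(Br)o1 | starting material
4 | 4-(benzyloxy)phenylboronic acid | OB(O)c1ccc(OCc2ccccc2)cc1 | starting material
5 | methyl 5-[4-(benzyloxy)phenyl]-4-bromofuran-2-carboxylate | COC(=O)c1cc(Br)c(-c2ccc(OCc3ccccc3)cc2)o1 | intermediate
6 | {2-[4-(benzyloxy)phenyl]-5-(methoxycarbonyl)furan-3-yl}magnesium chloride (LiCl complex) | COC(=O)c1cc([Mg]Cl)c(-c2ccc(OCc3ccccc3)cc2)o1 | intermediate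
7 | methyl 5-[4-(benzyloxy)phenyl]-4-{hydroxy[2,4,6-tris(benzyloxy)phenyl]methyl}furan-2-carboxylate (racemic) | COC(=O)c1cc(C(O)c2c(OCc3ccccc3)cc(OCc3ccccc3)cc2OCc2ccccc2)c(-c2ccc(OCc3ccccc3)cc2)o1 | intermediate
8 | methyl 5-[4-(benzyloxy)phenyl]-4-[2,4,6-tris(benzyloxy)benzoyl]furan-2-carboxylate | COC(=O)c1cc(C(=O)c2c(OCc3ccccc3)cc(OCc3ccccc3)cc2OCc2ccccc2)c(-c2ccc(OCc3ccccc3)cc2)o1 | intermediate
9 | 5-[4-(benzyloxy)phenyl]-4-[2,4,6-tris(benzyloxy)benzoyl]furan-2-carboxylic acid | OC(=O)c1cc(C(=O)c2c(OCc3ccccc3)cc(OCc3ccccc3)cc2OCc2ccccc2)c(-c2ccc(OCc3ccccc3)cc2)o1 | intermediate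
10 | 5-[4-(benzyloxy)phenyl]-4-[2,4,6-tris(benzyloxy)benzoyl]furan-2-carbonyl chloride | ClC(=O)c1cc(C(=O)c2c(OCc3ccccc3)cc(OCc3ccccc3)cc2OCc2ccccc2)c(-c2ccc(OCc3ccccc3)cc2)o1 | intermediate
11 | 2-diazo-1-{5-[4-(benzyloxy)phenyl]-4-[2,4,6-tris(benzyloxy)benzoyl]furan-2-yl}ethanone | [N-]=[N+]=CC(=O)c1cc(C(=O)c2c(OCc3ccccc3)cc(OCc3ccccc3)cc2OCc2ccccc2)c(-c2ccc(OCc3ccccc3)cc2)o1 | intermediate
12 | 1-(benzyloxy)-4-bromobenzene | Brc1ccc(OCc2ccccc2)cc1 | starting material
13 | ethyl 4-chloro-4-oxobutanoate | CCOC(=O)CCC(=O)Cl | starting material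
14 | 4-(benzyloxy)phenylmagnesium bromide | Br[Mg]c1ccc(OCc2ccccc2)cc1 | intermediate
15 | ethyl 4-[4-(benzyloxy)phenyl]-4-oxobutanoate | CCOC(=O)CCC(=O)c1ccc(OCc2ccccc2)cc1 | intermediate
16 | ethyl (4S)-4-[4-(benzyloxy)phenyl]-4-hydroxybutanoate | CCOC(=O)CC[C@H](O)c1ccc(OCc2ccccc2)cc1 | intermediate
17 | ethyl (4S)-4-[4-(benzyloxy)phenyl]-4-(triethylsilyloxy)butanoate | CCOC(=O)CC[C@H](O[Si](CC)(CC)CC)c1ccc(OCc2ccccc2)cc1 | intermediate
18 | lithium (5S)-5-[4-(benzyloxy)phenyl]-5-(triethylsilyloxy)pent-1-yn-1-olate | [Li]OC#CCC[C@H](O[Si](CC)(CC)CC)c1ccc(OCc2ccccc2)cc1 | intermediate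
19 | (S)-1-[4-(benzyloxy)phenyl]-1-(triethylsilyloxy)-5-(triisopropylsilyloxy)pent-4-yne | CC(C)[Si](OC#CCC[C@H](O[Si](CC)(CC)CC)c1ccc(OCc2ccccc2)cc1)(C(C)C)C(C)C | intermediate
20 | 2-{5-[4-(benzyloxy)phenyl]-4-[2,4,6-tris(benzyloxy)benzoyl]furan-2-yl}ethenone (furylketene) | O=C=Cc1cc(C(=O)c2c(OCc3ccccc3)cc(OCc3ccccc3)cc2OCc2ccccc2)c(-c2ccc(OCc3ccccc3)cc2)o1 | intermediate
21 | 4-furyl-2-[(3S)-3-aryl-3-(triethylsilyloxy)propyl]-3-(triisopropylsilyloxy)cyclobut-2-en-1-one (both epimers at the ring carbon) | O=C1C(CC[C@H](O[Si](CC)(CC)CC)c2ccc(OCc3ccccc3)cc2)=C(O[Si](C(C)C)(C(C)C)C(C)C)C1c1cc(C(=O)c2c(OCc3ccccc3)cc(OCc3ccccc3)cc2OCc2ccccc2)c(-c2ccc(OCc3ccccc3)cc2)o1 | intermediate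
22 | dienylketene O=C=C(chain)–C(OTIPS)=CH–furyl (furyl cis to the ketenyl carbon) | O=C=C(CC[C@H](O[Si](CC)(CC)CC)c1ccc(OCc2ccccc2)cc1)C(O[Si](C(C)C)(C(C)C)C(C)C)=Cc1cc(C(=O)c2c(OCc3ccccc3)cc(OCc3ccccc3)cc2OCc2ccccc2)c(-c2ccc(OCc3ccccc3)cc2)o1 | intermediate
23 | {2-[4-(benzyloxy)phenyl]-5-{(3S)-3-[4-(benzyloxy)phenyl]-3-(triethylsilyloxy)propyl}-4-hydroxy-6-(triisopropylsilyloxy)-1-benzofuran-3-yl}[2,4,6-tris(benzyloxy)phenyl]methanone | O=C(c1c(OCc2ccccc2)cc(OCc2ccccc2)cc1OCc1ccccc1)c1c(-c2ccc(OCc3ccccc3)cc2)oc2cc(O[Si](C(C)C)(C(C)C)C(C)C)c(CC[C@H](O[Si](CC)(CC)CC)c3ccc(OCc4ccccc4)cc3)c(O)c12 | intermediate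
24 | {2-[4-(benzyloxy)phenyl]-5-{(3S)-3-[4-(benzyloxy)phenyl]-3-hydroxypropyl}-4-hydroxy-6-(triisopropylsilyloxy)-1-benzofuran-3-yl}[2,4,6-tris(benzyloxy)phenyl]methanone | O=C(c1c(OCc2ccccc2)cc(OCc2ccccc2)cc1OCc1ccccc1)c1c(-c2ccc(OCc3ccccc3)cc2)oc2cc(O[Si](C(C)C)(C(C)C)C(C)C)c(CC[C@H](O)c3ccc(OCc4ccccc4)cc3)c(O)c12 | intermediate
25 | [(2R)-2,8-bis[4-(benzyloxy)phenyl]-5-(triisopropylsilyloxy)-3,4-dihydro-2H-furo[2,3-h]chromen-9-yl][2,4,6-tris(benzyloxy)phenyl]methanone (furan O on C7', aroyl-bearing carbon on C8' of the flavan) | O=C(c1c(OCc2ccccc2)cc(OCc2ccccc2)cc1OCc1ccccc1)c1c(-c2ccc(OCc3ccccc3)cc2)oc2cc(O[Si](C(C)C)(C(C)C)C(C)C)c3c(c12)O[C@@H](c1ccc(OCc2ccccc2)cc1)CC3 | intermediate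
26 | [(2R)-2,8-bis[4-(benzyloxy)phenyl]-5-hydroxy-3,4-dihydro-2H-furo[2,3-h]chromen-9-yl][2,4,6-tris(benzyloxy)phenyl]methanone | O=C(c1c(OCc2ccccc2)cc(OCc2ccccc2)cc1OCc1ccccc1)c1c(-c2ccc(OCc3ccccc3)cc2)oc2cc(O)c3c(c12)O[C@@H](c1ccc(OCc2ccccc2)cc1)CC3 | intermediate
27 | [(2R)-5-hydroxy-2,8-bis(4-hydroxyphenyl)-3,4-dihydro-2H-furo[2,3-h]chromen-9-yl](2,4,6-trihydroxyphenyl)methanone | O=C(c1c(O)cc(O)cc1O)c1c(-c2ccc(O)cc2)oc2cc(O)c3c(c12)O[C@@H](c1ccc(O)cc1)CC3 | intermediate
28 | (2S,3S,2'R)-ketal: 5,7-dihydroxy-2-(4-hydroxyphenyl)chroman-4-one whose C2 is bonded to O7' and whose C3 is bonded to C8' of (2'R)-4',5'-dihydroxyflavan, cis-fused dihydrofuran | O=C1c2c(O)cc(O)cc2O[C@@]2(c3ccc(O)cc3)Oc3cc(O)c4c(c3[C@@H]12)O[C@@H](c1ccc(O)cc1)CC4 | target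

## Step count and risk

Total: 16 steps. Longest linear sequence: 11 steps (3 → 5 → 7 → 8 → 9 → 11 → 23 → 24 → 25 → 26 → 27 → 28; the branch from 1 is equally long, the alkyne branch from 12 is 10).

**Step 16 (proposed new method).** The most likely failure is poor facial selectivity. The closure is reversible (retro-oxa-Michael through the enolate), the two ketals differ only in their relation to the remote C2' and should be close in energy, so a kinetic preference set by the alkaloid can erode, and closure may also stop short of completion. Fallback, from 27 and returning at 28: catalyst control is given up. The closure is left to equilibrate with an achiral base (NaOAc in aqueous methanol), as in the chalcone–flavanone isomerisation. The target is then separated by reversed-phase preparative HPLC from the (2R,3R,2'R)-diastereomer F1, which is returned to the same equilibration. Both operations are standard, and no material is lost because 27, 28 and F1 interconvert.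

**Step 11 (key step).** Three processes may interfere: excitation of the aroylfuran chromophore with hydrogen abstraction from an ortho benzyloxy group; loss of the ketene to dimerisation or to acylation of the product phenol; and arrest at the cyclobutenone stage if electrocyclisation onto the acyl-flanked furan β-carbon is slow. Fallback, from 11 and returning at 23: the same ketene is generated in the dark. Wolff rearrangement of 11 with PhCO2Ag and Et3N in aqueous dioxane gives {5-[4-(benzyloxy)phenyl]-4-[2,4,6-tris(benzyloxy)benzoyl]furan-2-yl}acetic acid F2. Oxalyl chloride converts it into the acyl chloride F3. Slow addition of Et3N to F3 and 19 in toluene, followed by heating, forms 20 by dehydrochlorination and carries it through 21 and 22 to 23.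

**Step 3.** Exchange at the β-bromide may be slow enough for attack of the magnesium reagents on the ester to compete. Fallback, from 5 and returning at 8 (skipping 7): the polarity is reversed. Alkoxycarbonylation of 5 (Pd(OAc)2, Xantphos, CO, 2-(trimethylsilyl)ethanol, Et3N) gives the mixed diester 2-methyl 4-[2-(trimethylsilyl)ethyl] 5-[4-(benzyloxy)phenyl]furan-2,4-dicarboxylate F4. TBAF releases 2-[4-(benzyloxy)phenyl]-5-(methoxycarbonyl)furan-3-carboxylic acid F5. The mixed anhydride of F5 with trifluoroacetic anhydride then acylates the very electron-rich arene 1 without a Lewis acid.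

**Step 10.** The carbenoid rearrangement may be incomplete, or the ynolate may be silylated on carbon to give a silylketene. Fallback, from 17 and returning at 19: DIBAL-H at −78 °C gives (4S)-4-[4-(benzyloxy)phenyl]-4-(triethylsilyloxy)butanal F6. The Ohira–Bestmann reagent converts it into the terminal alkyne (S)-{1-[4-(benzyloxy)phenyl]pent-4-yn-1-yl}oxytriethylsilane F7. Its lithium acetylide is oxidised with LiOOt-Bu to the ynolate and trapped with TIPSOTf.

**Step 13.** The oxyphosphonium intermediate sits on a 4-alkoxybenzylic carbon, so partial ionisation would lower the stereochemical fidelity of the inversion, and elimination to the styrene may compete. Fallback, from 24 and returning at 25: the carbinol is oxidised (Dess–Martin periodinane) to the ketone F8. Acid-catalysed cyclodehydration (PPTS, toluene) gives the 2-aryl-4H-chromene F9. The stereocentre is then set by asymmetric hydrogenation with [Ir(cod)(tBu-PHOX)]BArF and H2, the ligand enantiomer being chosen for (R)-C2'.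

## Further compounds

F1 | step 16 | (2R,3R,2'R)-diastereomer of 28 | O=C1c2c(O)cc(O)cc2O[C@]2(c3ccc(O)cc3)Oc3cc(O)c4c(c3[C@H]12)O[C@@H](c1ccc(O)cc1)CC4
F2 | step 11 | {5-[4-(benzyloxy)phenyl]-4-[2,4,6-tris(benzyloxy)benzoyl]furan-2-yl}acetic acid | OC(=O)Cc1cc(C(=O)c2c(OCc3ccccc3)cc(OCc3ccccc3)cc2OCc2ccccc2)c(-c2ccc(OCc3ccccc3)cc2)o1
F3 | step 11 | {5-[4-(benzyloxy)phenyl]-4-[2,4,6-tris(benzyloxy)benzoyl]furan-2-yl}acetyl chloride | ClC(=O)Cc1cc(C(=O)c2c(OCc3ccccc3)cc(OCc3ccccc3)cc2OCc2ccccc2)c(-c2ccc(OCc3ccccc3)cc2)o1
F4 | step 3 | 2-methyl 4-[2-(trimethylsilyl)ethyl] 5-[4-(benzyloxy)phenyl]furan-2,4-dicarboxylate | COC(=O)c1cc(C(=O)OCC[Si](C)(C)C)c(-c2ccc(OCc3ccccc3)cc2)o1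
F5 | step 3 | 2-[4-(benzyloxy)phenyl]-5-(methoxycarbonyl)furan-3-carboxylic acid | COC(=O)c1cc(C(=O)O)c(-c2ccc(OCc3ccccc3)cc2)o1
F6 | step 10 | (4S)-4-[4-(benzyloxy)phenyl]-4-(triethylsilyloxy)butanal | O=CCC[C@H](O[Si](CC)(CC)CC)c1ccc(OCc2ccccc2)cc1
F7 | step 10 | (S)-{1-[4-(benzyloxy)phenyl]pent-4-yn-1-yl}oxytriethylsilane | C#CCC[C@H](O[Si](CC)(CC)CC)c1ccc(OCc2ccccc2)cc1
F8 | step 13 | {2-[4-(benzyloxy)phenyl]-5-{3-[4-(benzyloxy)phenyl]-3-oxopropyl}-4-hydroxy-6-(triisopropylsilyloxy)-1-benzofuran-3-yl}[2,4,6-tris(benzyloxy)phenyl]methanone | O=C(c1c(OCc2ccccc2)cc(OCc2ccccc2)cc1OCc1ccccc1)c1c(-c2ccc(OCc3ccccc3)cc2)oc2cc(O[Si](C(C)C)(C(C)C)C(C)C)c(CCC(=O)c3ccc(OCc4ccccc4)cc3)c(O)c12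
F9 | step 13 | [2,8-bis[4-(benzyloxy)phenyl]-5-(triisopropylsilyloxy)-4H-furo[2,3-h]chromen-9-yl][2,4,6-tris(benzyloxy)phenyl]methanone | O=C(c1c(OCc2ccccc2)cc(OCc2ccccc2)cc1OCc1ccccc1)c1c(-c2ccc(OCc3ccccc3)cc2)oc2cc(O[Si](C(C)C)(C(C)C)C(C)C)c3c(c12)OC(c1ccc(OCc2ccccc2)cc1)=CC3
A1 | alternative 1 | [(2R)-5-(benzyloxy)-2,8-bis[4-(benzyloxy)phenyl]-3,4-dihydro-2H-furo[2,3-h]chromen-9-yl][2,4,6-tris(benzyloxy)phenyl]methanone | O=C(c1c(OCc2ccccc2)cc(OCc2ccccc2)cc1OCc1ccccc1)c1c(-c2ccc(OCc3ccccc3)cc2)oc2cc(OCc3ccccc3)c3c(c12)O[C@@H](c1ccc(OCc2ccccc2)cc1)CC3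
A2 | alternative 1 | (2R)-5-(benzyloxy)-2-[4-(benzyloxy)phenyl]-8-{[4-(benzyloxy)phenyl]ethynyl}chroman-7-ol | Oc1cc(OCc2ccccc2)c2c(c1C#Cc1ccc(OCc3ccccc3)cc1)O[C@@H](c1ccc(OCc3ccccc3)cc1)CC2
A3 | alternative 1 | 1,3,5-tris(benzyloxy)-2-iodobenzene | Ic1c(OCc2ccccc2)cc(OCc2ccccc2)cc1OCc1ccccc1
A4 | alternative 2 | tetrabenzyl ether of 28 (benzyl on the 5-, 7-, C2-aryl and 5'-oxygens, flavan 4'-OH free) | O=C1c2c(OCc3ccccc3)cc(OCc3ccccc3)cc2O[C@@]2(c3ccc(OCc5ccccc5)cc3)Oc3cc(OCc5ccccc5)c4c(c3[C@@H]12)O[C@@H](c1ccc(O)cc1)CC4
A5 | alternative 2 | ketal core configured as in 28, with CH2OH on C4a', free OH on C8a' and four benzyl ethers | O=C1c2c(OCc3ccccc3)cc(OCc3ccccc3)cc2O[C@@]2(c3ccc(OCc5ccccc5)cc3)Oc3cc(OCc5ccccc5)c(CO)c(O)c3[C@@H]12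
A6 | alternative 2 | 4-vinylphenol | C=Cc1ccc(O)cc1
A7 | alternative 3 | 5,7-bis(benzyloxy)-3-{(2R)-5,7-bis(benzyloxy)-2-[4-(benzyloxy)phenyl]chroman-8-yl}-4H-chromen-4-one | O=c1c(-c2c(OCc3ccccc3)cc(OCc3ccccc3)c3c2O[C@@H](c2ccc(OCc4ccccc4)cc2)CC3)coc2cc(OCc3ccccc3)cc(OCc3ccccc3)c12
A8 | alternative 3 | (E)-1-[2,4-bis(benzyloxy)-6-hydroxyphenyl]-3-{(2R)-5,7-bis(benzyloxy)-2-[4-(benzyloxy)phenyl]chroman-8-yl}prop-2-en-1-one | O=C(/C=C/c1c(OCc2ccccc2)cc(OCc2ccccc2)c2c1O[C@@H](c1ccc(OCc3ccccc3)cc1)CC2)c1c(O)cc(OCc2ccccc2)cc1OCc1ccccc1
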